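Early in the amber run, at 0.500 min, the readings show nearly all of the left-handed substrate gone, while the right-handed substrate has fallen from half of the charge to just 45.7%.

| setting | blue | amber | flask |
|---|---|---|---|
| left-handed substrate | 1.1 M | 1.8 M | 0.80 M |
| right-handed substrate | 1.1 M | 1.8 M | 0.80 M |
| gas | 32 mM (held) | 32 mM (held) | 32 mM (held) |
| free catalyst | 5 mol% | 5 mol% | 5 mol% |
| remark | run made earlier | run made earlier |  |
| time |  |  | 5.0 min |

| run | time / min | right-handed substrate / % | left-handed substrate / % |
|---|---|---|---|
| blue | 0.833 | 41.7 | 0 |
| blue | 1.50 | 35.8 | 0.1 |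
| blue | 2.50 | 27.4 | 0.6 |
| blue | 3.00 | 24.8 | 0 |
| blue | 4.00 | 19.3 | 0 |
| blue | 5.00 | 16.1 | 0 |
| blue | 6.00 | 13.7 | 0 |
| amber | 0.500 | 45.7 | 1.4 |
| amber | 0.667 | 43.3 | 0 |
| amber | 1.00 | 37.8 | 0.1 |
| amber | 1.50 | 31.1 | 0 |
| amber | 2.50 | 21.8 | 0.3 |
| amber | 4.00 | 13.6 | 0.2 |
| amber | 6.00 | 7.7 | 0 |

(each reading ± 0.3 percentage points)

- free catalyst is single-handed; left-handed substrate and right-handed substrate are mirror images of each other, charged as a racemate, each of them at the stated concentration
- at the start none of the gas is in solution

1. whether the excess of right-handed substrate over left-handed substrate among what is left of the two reaches 90% by 5.0 min (yes / no)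
2. the highest excess of right-handed substrate over left-handed substrate among what is left of the two up to 5.0 min

That amber reading, with its scatter of 0.3 percentage points, gives a selectivity factor, the ratio of the logarithms of the surviving fractions of the two substrates, of about 39.8. If the factor holds in the flask, the excess reaches 90% once the right-handed substrate is down to 46.3% of the charge, and I call this level the mark. The blue run is already below the mark at its first reading, with 41.7% at 0.833 min. If times stretch inversely with the charge, my own reckoning from blue puts the flask past the mark by 1.15 min, earlier than the 5.0 min allowed.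

The forecast says yes, with a top excess of 99.9%, the wanted excess being “reached within about a minute”.

The flask gives yes, with a top excess of 100%.

    free catalyst + left-handed substrate ⇌ catalyst intermediate A (K = 9.20 /M, k = 52.0 /M/s)
    free catalyst + right-handed substrate ⇌ catalyst intermediate B (K = 0.400 /M, k = 16.0 /M/s)
    reagent + catalyst intermediate A → free catalyst + left-handed product (k = 37.0 /M/s)
    reagent + catalyst intermediate B → free catalyst + right-handed product (k = 16.0 /M/s)
    gas ⇌ reagent, rate k5*(csat - [reagent]) (kL = 17.0 /s)
    2 free catalyst ⇌ resting dimer, settled at all times (K = 16.0 /M)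
    free catalyst → spent catalyst (k = 0.00580 /s)

In the flask the excess reaches 90% at 0.548 min, earlier than the 5.0 min allowed, with 46.3% of the charge still right-handed substrate. The loss of free catalyst and left-handed substrate to catalyst intermediate A, taken forward alone with the charge held, has a half-life of 0.33 s, shorter than 5.0 min, and at 5.00 min the flask holds 0% left-handed substrate and 21.0% right-handed substrate, below the mark.

All runs are calculated from invented constants; scatter was added.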